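**Retrosynthetic overview**

1. The target, (3S)-7-hydroxy-3-(7-methoxy-2,2-dimethyl-2H-chromen-6-yl)chroman-4-one, comes from its 7-O-silyl ether by a final base-free desilylation.
2. Key disconnection: the C3–aryl bond. C3 of a racemic 3-bromochroman-4-one is the electrophile (an enolonium / alpha-keto cation equivalent) and the chromenyl ring enters as an arylzinc; one enantioconvergent NiCl2(DME)/chiral pybox coupling makes the bond and sets (S)-C3.
3. The bromoketone comes from commercial 7-hydroxychroman-4-one by one-pot bis-silylation and NBS bromination.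
4. The arylzinc comes from 6-bromo-7-methoxy-2,2-dimethyl-2H-chromene, made from 4-bromo-3-methoxyphenol and prenal.
5. Ring order: the pyran ring of the chromene is the only ring built (first step); the chromanone is bought intact and the two bicycles are joined last.

Assumption: the sense of induction of the nickel/pybox catalyst on this substrate is fixed by one analytical run (chiral HPLC and ECD). The ligand is written as the (S,S)-enantiomer, and its mirror image is used if that run gives the (R)-ketone.

**Route**

Step 1
Reactants: 1 4-bromo-3-methoxyphenol; 2 3-methylbut-2-enal (prenal)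
Product: 4 6-bromo-7-methoxy-2,2-dimethyl-2H-chromene, via o-quinone methide 3 (not isolated)
Conditions: PhB(OH)2 (1.0 equiv, recovered), AcOH (cat.), toluene, reflux, Dean–Stark, 24 h
Reagents that add atoms: none
Why: Phenylboronic acid templates ortho-condensation of the phenol with prenal at the unhindered carbon para to OMe, and the resulting o-quinone methide 3 closes by oxa-6π electrocyclisation to the 2,2-dimethyl-2H-chromene (boronic acid-mediated phenol–enal chromene annulation).

Step 2
Reactants: 5 7-hydroxychroman-4-one
Product: 7 rac-3-bromo-7-[(tert-butyldimethylsilyl)oxy]chroman-4-one, via bis-silyl enol ether 6 (not isolated)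
Conditions: TBSOTf (2.3 equiv), Et3N (3 equiv), CH2Cl2, 0 °C to rt; dilute with hexane, filter off the ammonium salt, concentrate; then NBS (1.0 equiv), THF, -78 °C
Reagents that add atoms: tert-butyldimethylsilyl trifluoromethanesulfonate (TBSOTf), CC(C)(C)[Si](C)(C)OS(=O)(=O)C(F)(F)F; N-bromosuccinimide (NBS), O=C1CCC(=O)N1Br
Why: Soft enolisation silylates both the phenol and the ketone enol, and NBS then brominates the electron-rich C3 of enol ether 6 with loss of the enol silyl group while the aryl silyl ether stays (silyl enol ether alpha-bromination); C3 is deliberately left racemic.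

Step 3
Reactants: 4 6-bromo-7-methoxy-2,2-dimethyl-2H-chromene; 7 rac-3-bromo-7-[(tert-butyldimethylsilyl)oxy]chroman-4-one
Product: 10 (3S)-7-[(tert-butyldimethylsilyl)oxy]-3-(7-methoxy-2,2-dimethyl-2H-chromen-6-yl)chroman-4-one, via arylmagnesium bromide 8 (not isolated), via arylzinc iodide 9 (not isolated)
Conditions: 4 (1.5 equiv), Mg turnings, THF, 40 °C; ZnI2 (1.6 equiv), THF, rt; then 7 (1.0 equiv), NiCl2(DME) (5 mol %), 2,6-bis[(4S,5S)-4-(methoxymethyl)-5-phenyl-4,5-dihydro-1,3-oxazol-2-yl]pyridine (6.5 mol %), DME/THF, -30 °C, 6 h; quench cold with EtOH, then aq NH4Cl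
Reagents that add atoms: none
Why: Proposed new method: the C3 bromide of 7 acts as an enolonium (alpha-keto cation) equivalent in an enantioconvergent nickel/pybox Negishi arylation, in which monovalent nickel abstracts bromine from either enantiomer of 7 to give a planar C3 alpha-keto radical, the chiral aryl–nickel complex captures it on one face, and reductive elimination from trivalent nickel forms the C3–aryl bond as the (S)-isomer with no Brønsted base present to epimerise it; the closest known reaction type is the nickel/pybox-catalysed asymmetric Negishi arylation of racemic acyclic alpha-bromoketones with ArZnI at -30 °C, extended here to a cyclic beta-aryloxy bromoketone and an ortho-methoxy arylzinc.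

Step 4
Reactants: 10 (3S)-7-[(tert-butyldimethylsilyl)oxy]-3-(7-methoxy-2,2-dimethyl-2H-chromen-6-yl)chroman-4-one
Product: 11 (3S)-7-hydroxy-3-(7-methoxy-2,2-dimethyl-2H-chromen-6-yl)chroman-4-one
Conditions: KHF2 (2.5 equiv), MeOH, rt, 1 h
Reagents that add atoms: none
Why: Bifluoride cleaves the electron-poor aryl silyl ether under mildly acidic, base-free conditions, so the enolisable C3 stereocentre and the acid-sensitive chromene are untouched (fluoride-mediated desilylation).

The ee of 10 and 11 is checked by chiral HPLC; 11 can be recrystallised to upgrade it.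

**Compound list**

1 | 4-bromo-3-methoxyphenol | COc1cc(O)ccc1Br | starting material
2 | 3-methylbut-2-enal (prenal) | CC(C)=CC=O | starting material
3 | (6Z)-4-bromo-3-methoxy-6-(3-methylbut-2-en-1-ylidene)cyclohexa-2,4-dien-1-one (o-quinone methide) | O=C1C=C(OC)C(Br)=C/C1=C/C=C(C)C | intermediate (not isolated)
4 | 6-bromo-7-methoxy-2,2-dimethyl-2H-chromene | COc1cc2c(cc1Br)C=CC(C)(C)O2 | intermediate
5 | 7-hydroxychroman-4-one | O=C1CCOc2cc(O)ccc12 | starting material
6 | 4,7-bis[(tert-butyldimethylsilyl)oxy]-2H-chromene (bis-silyl enol ether) | CC(C)(C)[Si](C)(C)OC1=CCOc2cc(O[Si](C)(C)C(C)(C)C)ccc12 | intermediate (not isolated)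
7 | rac-3-bromo-7-[(tert-butyldimethylsilyl)oxy]chroman-4-one | CC(C)(C)[Si](C)(C)Oc1ccc2c(c1)OCC(Br)C2=O | intermediate
8 | (7-methoxy-2,2-dimethyl-2H-chromen-6-yl)magnesium bromide | COc1cc2c(cc1[Mg]Br)C=CC(C)(C)O2 | intermediate (not isolated)
9 | (7-methoxy-2,2-dimethyl-2H-chromen-6-yl)zinc iodide | COc1cc2c(cc1[Zn]I)C=CC(C)(C)O2 | intermediate (not isolated)
10 | (3S)-7-[(tert-butyldimethylsilyl)oxy]-3-(7-methoxy-2,2-dimethyl-2H-chromen-6-yl)chroman-4-one | COc1cc2c(cc1[C@H]1COc3cc(O[Si](C)(C)C(C)(C)C)ccc3C1=O)C=CC(C)(C)O2 | intermediate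
11 | (3S)-7-hydroxy-3-(7-methoxy-2,2-dimethyl-2H-chromen-6-yl)chroman-4-one | COc1cc2c(cc1[C@H]1COc3cc(O)ccc3C1=O)C=CC(C)(C)O2 | target

**Step count and risks**

Total steps: 4. Longest linear sequence: 3 steps (1 → 4 → 10 → 11, or 5 → 7 → 10 → 11).

Most likely to fail, in order:

Step 3 (key coupling). Risks: the ortho-methoxy arylzinc and the cyclic beta-aryloxy bromoketone lie outside the proven scope, so the chiral pocket may give low conversion or low ee; HBr loss from 7 to the chromone can compete. Fallback, setting out from 7 (with arylzinc 9 made from 4 as before) and returning at 10: couple 7 with 9 under a less hindered achiral catalyst, NiCl2(DME) with 4,4'-di-tert-butyl-2,2'-bipyridine in THF at 0 °C to rt, to give racemic 7-[(tert-butyldimethylsilyl)oxy]-3-(7-methoxy-2,2-dimethyl-2H-chromen-6-yl)chroman-4-one F1. The stereocentre is then set separately by asymmetric transfer hydrogenation with dynamic kinetic resolution, using RuCl[(S,S)-TsDPEN](p-cymene) and HCO2H/Et3N in EtOAc at rt; the ketone racemises through its enol while one enantiomer is reduced, giving (3S,4S)-7-[(tert-butyldimethylsilyl)oxy]-3-(7-methoxy-2,2-dimethyl-2H-chromen-6-yl)chroman-4-ol F2 (cis). Oxidation of C4 with Dess–Martin periodinane in CH2Cl2 at 0 °C, which does not touch C3, then gives 10.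

Step 2 (one-pot silylation and bromination). Risks: residual amine can eliminate HBr from 7 to the chromone, and NBS can over-brominate or attack ring A. Fallback, setting out from 5 and returning at 7: protect the phenol alone with TBSCl and imidazole in DMF to give 7-[(tert-butyldimethylsilyl)oxy]chroman-4-one F3. This ketone is then brominated directly through its enol under amine-free conditions with CuBr2 (2 equiv) in EtOAc/CHCl3 at reflux to give 7.

Step 1 (chromene annulation). Risks: the bromine lowers the nucleophilicity of the phenol, and some closure between OH and OMe would give the 5-methoxy isomer. Fallback, setting out from 1 and returning at 4: O-alkylate 1 with 3-chloro-3-methylbut-1-yne (DBU, CuCl2 cat., MeCN, 0 °C) to give 1-bromo-2-methoxy-4-[(2-methylbut-3-yn-2-yl)oxy]benzene F4. Heating this ether in N,N-diethylaniline at 190 °C triggers aromatic propargyl Claisen rearrangement to the less hindered ortho carbon, 1,5-H shift and oxa-6π electrocyclisation, giving 4.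

**Further compounds**

F1 | step 3 | rac-7-[(tert-butyldimethylsilyl)oxy]-3-(7-methoxy-2,2-dimethyl-2H-chromen-6-yl)chroman-4-one | COc1cc2c(cc1C1COc3cc(O[Si](C)(C)C(C)(C)C)ccc3C1=O)C=CC(C)(C)O2
F2 | step 3 | (3S,4S)-7-[(tert-butyldimethylsilyl)oxy]-3-(7-methoxy-2,2-dimethyl-2H-chromen-6-yl)chroman-4-ol | COc1cc2c(cc1[C@H]1COc3cc(O[Si](C)(C)C(C)(C)C)ccc3[C@H]1O)C=CC(C)(C)O2
F3 | step 2 | 7-[(tert-butyldimethylsilyl)oxy]chroman-4-one | CC(C)(C)[Si](C)(C)Oc1ccc2c(c1)OCCC2=O
F4 | step 1 | 1-bromo-2-methoxy-4-[(2-methylbut-3-yn-2-yl)oxy]benzene | COc1cc(OC(C)(C)C#C)ccc1Br
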